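Remark on the chemistry: the pyranone enol ethers are drawn as 4‑benzyloxy‑2‑pyranones. An O2‑benzyl (4‑pyranone) isomer, should any form in step 6, holds the same atoms and would release the same 4‑hydroxy‑2‑pyranone in the last step. (R)‑2‑Methylbutanoic acid of high enantiomeric purity is taken as purchasable.

## Analysis of the target

The target is a hexasubstituted benzene with no fused rings. It is a phloroglucinol with hydroxyls on C2, C4 and C6, a (2R)‑2‑methylbutanoyl group on C1, and on each of C3 and C5 a CH2 bridge to C3 of a 6‑ethyl‑4‑hydroxy‑5‑methyl‑2H‑pyran‑2‑one ring. The only stereocenter is the α‑carbon of the aryl ketone. It relates to no other stereocenter, so it has to be bought in and then kept away from enolising conditions (strong base, Lewis acid with an acid chloride, long heating). The sensitive groups are five acidic hydroxyls (three phenolic, two vinylogous acids), two lactones that are also dienes, and two doubly activated CH2 bridges that can fragment by retro‑Michael reaction under base and heat. The difficulty is that every ring carbon is substituted and that the usual Friedel–Crafts acylation of the electron‑rich core would expose the α‑branched acyl unit to a Lewis acid. The two arms are identical, so both can be introduced in one operation on the two free carbons of a phenol. The strategy rests on the adjacent pair C1 (acyl) and C2 (hydroxyl), flanked by the oxygen‑bearing C6 on the acyl side and by the CH2‑bearing C3 on the hydroxyl side. An aryne spanning C1–C2 can take up hydroxyl and acyl together, and the C6 oxygen decides which carbon receives which.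

## Retrosynthetic reasoning

Target 18 is traced back to the tetrabenzyl ether 17 by cutting four O–CH2Ph bonds. The acidic hydroxyls cannot be free in the aryne step, where they would act as proton donors and nucleophiles. Benzyl ethers withstand fluoride and base and leave under neutral hydrogenolysis, so the stereocenter is not touched. The fifth hydroxyl, on the carbon next to the acyl group, needs no protection because the key step creates it.

In 17 the aryl–C(=O) bond and the neighbouring aryl–O bond are cut together. These are the only bonds that tie the stereogenic unit to the ring. Cutting both leads to aryne 16 and carboxylate 15, so the acyl unit arrives as the intact acid 14 and never as an acid chloride–Lewis acid complex. The pattern of 17, oxygen beside the acyl carbon and CH2 beside the hydroxyl carbon, matches the polarisation of an aryne that has an alkoxy neighbour. Forward, the aryne has to be released from the ortho‑silylaryl triflate 13, the carboxylate oxygen has to add at the carbon remote from the benzyloxy group, and the acyl shift has to outrun protonation. For that reason 14 is converted into salt 15 beforehand.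

Triflate 13 comes from phenol 12 by cutting the S–O bond, and 12 from the bis(hydroxypyranone) 11 by cutting the two enol O–benzyl bonds. The order matters. A sulfonylating agent would go to the more acidic pyranone hydroxyls first, so these are etherified while the phenol is still free, and the acidity gap between enol and phenol gives the selectivity.

In 11 each bridge is cut on both sides, ring–CH2 and CH2–C3 of the pyranone. Both bonds lie next to nucleophilic carbons, the ortho and para positions of a phenol and C3 of an enolised 1,3‑dicarbonyl, so a one‑carbon electrophile can join them. This leads to silyl phenol 8 and two equivalents of pyranone 4, passing through Mannich base 9 and alkylidene dione 10. Phenol 8 has exactly two unsubstituted ring carbons, so no regiochemical choice arises and both arms are gained in one operation. The forward step has to leave the C–Si bond intact, which calls for a basic medium.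

The C–Si bond of 8 is cut back to the aryl silyl ether 7 (retro‑Brook shift after halogen–lithium exchange) and the C–Br bond of bromophenol 6 to the symmetrical phenol 5. Silicon is introduced before the arms because the organolithium step would not tolerate two lactones. In 5 the two positions ortho to the hydroxyl are equivalent, so monobromination there gives a single compound.

Pyranone 4 is cut at C4–C5 and O1–C2 into the silyl enol ether 2 and malonyl dichloride 3, and 2 goes back to pentan‑3‑one 1. The symmetrical ketone gives one enol ether constitution, and the annulation puts ethyl on C6, methyl on C5 and leaves C3 free for the bridge.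

## Alternatives that were turned down

Alternative 1: The two ring–CH2 bonds are cut with the acyl group already on the ring. In the forward key step the dibromide (2R)‑1‑[3,5‑dibromo‑2,4,6‑tris(methoxymethoxy)phenyl]‑2‑methylbutan‑1‑one A2 would be coupled twice with {[6‑ethyl‑4‑(methoxymethoxy)‑5‑methyl‑2‑oxo‑2H‑pyran‑3‑yl]methyl}zinc bromide A3, using Pd(OAc)2 and a dicyclohexyl(biaryl)phosphine in a twofold Negishi reaction. The product is the pentakis(methoxymethyl) ether A1, from which acid would free the five hydroxyls.
- For: the substitution pattern is fixed by the substrate, so no regiochemical question arises. On this point the alternative is stronger than the chosen route, which depends on the orientation of an aryne addition. An sp2–sp3 coupling with an organozinc reagent also tolerates ketone and lactone.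
- Against: each C–Br bond of A2 lies between two alkoxy groups on an electron‑rich ring, so oxidative addition is slow, it has to succeed twice, and reduction of C–Br competes. A3 needs a 3‑(halomethyl)pyranone and several steps per arm, and zinc insertion beside a vinylogous ester invites homocoupling. The stereocenter has to enter at the outset by Friedel–Crafts acylation under a Lewis acid, where an α‑branched acyl chloride can racemise through its enol or ketene. It must then survive bromination, base‑mediated acetal formation, the coupling and five acidic acetal cleavages.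
- Comparison: the chosen route brings the stereocenter in at the penultimate step without Lewis acid and installs both arms in a single operation from 4. It gives up the regiochemical certainty of A1.

Alternative 2: C3–C4 of each pyranone is cut. In the forward key step the bis(enol ester) A5 carries two 3‑arylpropanoate chains, each esterified to the Z‑enol of methyl 2‑methyl‑3‑oxopentanoate. LiN(SiMe3)2 would deprotonate each chain at the carbon beside the bridge CH2, and each enolate would attack the methyl ester across the enol double bond in a twofold Dieckmann closure. The product is 3,3'‑{[2,4,6‑tris(benzyloxy)‑1,3‑phenylene]bis(methylene)}bis(6‑ethyl‑4‑hydroxy‑5‑methyl‑2H‑pyran‑2‑one) A4.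
- For: both closures are intramolecular and six‑membered. The bridge carbons come from ordinary arylpropanoate chemistry, so neither a phenol–pyranone coupling nor an aryne is needed. In the certainty of each bond formation this is the more conservative plan, and it avoids the pyranone self‑coupling that threatens step 5 of the chosen route.
- Against: the enolate of an enol ester can expel the β‑keto ester enolate and form a ketene, or pass its acyl group to another molecule, and the closure must succeed twice from a defined Z geometry. More seriously, A4 has no acyl group. The last ring carbon, between two benzyloxy groups, would have to be acylated with the chiral acid chloride and a Lewis acid in the presence of three benzyl ethers and two free pyranone hydroxyls, so the stereocenter problem is postponed and not solved. The route to A5 is also longer.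
- Comparison: the chosen route makes the pyranone once, on small molecules, and places acyl and hydroxyl in one step.

Alternative 3: C4–C5 and O1–C2 of both pyranones are cut, the same bonds that step 2 of the chosen route makes, but at the end and on a core that already carries the acyl group. In the forward key step the tetra‑acid chloride A7, 2,2'‑{[2,4,6‑tris(benzyloxy)‑5‑[(2R)‑2‑methylbutanoyl]‑1,3‑phenylene]bis(methylene)}bis(propanedioyl dichloride), would be annulated at each malonyl unit with silyl enol ether 2. The product is the 2,4,6‑tri‑O‑benzyl ether of the target, A6, one hydrogenolysis from 18.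
- For: it is fully convergent, uses the cheapest building blocks and the annulation type of steps 1 and 2, and ends with the same single deprotection as the chosen route, so the end game is equally short.
- Against: A7 is a fourfold acid chloride of two monosubstituted malonic acids. These lose HCl to acyl ketenes, and two bifunctional electrophiles on one ring can cross‑link with the bifunctional 2. Four acylations must all take the right course, and four equivalents of HCl are set free beside three aryl benzyl ethers and an enolisable ketone. Acid chloride formation has to be carried out next to the stereocenter, and the core of A7 again needs the acyl group installed early.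
- Comparison: the chosen route runs this annulation once, where it is clean, and keeps the sensitive acyl unit out of all acid chloride chemistry.

Key step: step 8

## Route

Step 1
Reactants: 1 pentan‑3‑one
Product: 2 (Z)‑trimethyl(pent‑2‑en‑3‑yloxy)silane
Conditions: TMSOTf, Et3N, CH2Cl2, 0 °C
Reagents that add atoms: trimethylsilyl trifluoromethanesulfonate, C[Si](C)(C)OS(=O)(=O)C(F)(F)F
Why: Soft enolisation, in which the silyl triflate activates the carbonyl and the amine removes an α‑proton; the symmetrical ketone gives one constitution, mainly Z, and the geometry is of no consequence because both isomers lead to the same pyranone.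

Step 2
Reactants: 2 (Z)‑trimethyl(pent‑2‑en‑3‑yloxy)silane; 3 malonyl dichloride
Product: 4 6‑ethyl‑4‑hydroxy‑5‑methyl‑2H‑pyran‑2‑one
Conditions: Et2O, −78 °C → rt
Reagents that add atoms: none
Why: Acylative annulation of a silyl enol ether with malonyl dichloride: C‑acylation at the enol carbon forms C4–C5, the enol oxygen of the resulting diketone closes on the second acid chloride (O1–C2, six‑membered lactone), and tautomerisation gives the 4‑hydroxy‑2‑pyranone with C3 unsubstituted.

Step 3
Reactants: 5 3,5‑bis(benzyloxy)phenol
Product: 6 3,5‑bis(benzyloxy)‑2‑bromophenol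
Conditions: NBS (1.0 equiv), CH2Cl2, −78 °C
Reagents that add atoms: N‑bromosuccinimide, O=C1CCC(=O)N1Br
Why: Electrophilic aromatic bromination; the two positions ortho to the hydroxyl are equivalent and less hindered than C4 between the two benzyloxy groups, and one equivalent at low temperature should hold the reaction at the monobromide.

Step 4
Reactants: 6 3,5‑bis(benzyloxy)‑2‑bromophenol
Product: 8 3,5‑bis(benzyloxy)‑2‑(trimethylsilyl)phenol, via aryl trimethylsilyl ether 7 (not isolated)
Conditions: (Me3Si)2NH, THF, reflux, then evaporation; n‑BuLi, THF, −78 °C → rt; aq NH4Cl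
Reagents that add atoms: hexamethyldisilazane, C[Si](C)(C)N[Si](C)(C)C
Why: O‑Silylation, then bromine–lithium exchange and a 1,3 O→C silyl shift (retro‑Brook rearrangement) driven by formation of the phenoxide, the standard entry to ortho‑silyl phenols; the electron‑rich C–Si bond is acid‑labile, so the quench is mild and 8 should be purified on amine‑deactivated silica.

Step 5
Reactants: 8 3,5‑bis(benzyloxy)‑2‑(trimethylsilyl)phenol; 4 6‑ethyl‑4‑hydroxy‑5‑methyl‑2H‑pyran‑2‑one (two equivalents)
Product: 11 3,5‑bis(benzyloxy)‑2,4‑bis[(6‑ethyl‑4‑hydroxy‑5‑methyl‑2‑oxo‑2H‑pyran‑3‑yl)methyl]‑6‑(trimethylsilyl)phenol, via Mannich base 9 (not isolated), via methylidene dione 10 (not isolated)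
Conditions: 4 (2.3 equiv), CH2=NMe2+ I− (2.3 equiv), MeCN, rt; then 8, Et3N, 40 °C
Reagents that add atoms: N,N‑dimethylmethyleneiminium iodide, C[N+](C)=C.[I-]
Why: Mannich reaction at C3 of 4 gives 9, which loses dimethylamine to the alkylidene dione 10; the phenol(ate) 8 adds to this strong Michael acceptor through its two unsubstituted ring carbons (C4 and C6 of 8) and re‑aromatises, the established Mannich–elimination–Michael way of joining phenols and 4‑hydroxypyranones by a CH2 bridge. Forming 9 first keeps free 4 low, which holds back the methylene‑bis(pyranone) dimer, and the amine‑buffered medium guards the C–Si bond against protodesilylation.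

Step 6
Reactants: 11 3,5‑bis(benzyloxy)‑2,4‑bis[(6‑ethyl‑4‑hydroxy‑5‑methyl‑2‑oxo‑2H‑pyran‑3‑yl)methyl]‑6‑(trimethylsilyl)phenol
Product: 12 3,5‑bis(benzyloxy)‑2,4‑bis{[4‑(benzyloxy)‑6‑ethyl‑5‑methyl‑2‑oxo‑2H‑pyran‑3‑yl]methyl}‑6‑(trimethylsilyl)phenol
Conditions: BnOH (2.2 equiv), PPh3, DIAD, THF, 0 °C → rt
Reagents that add atoms: benzyl alcohol, OCc1ccccc1
Why: Mitsunobu etherification; the pyranone enols (pKa near 5) protonate the betaine and their anions are O‑alkylated by the benzyloxyphosphonium ion, while the far less acidic phenol, flanked by silyl and CH2 groups, stays protonated. Mitsunobu alkylation of 4‑hydroxy‑2‑pyranones goes on oxygen, and the neutral medium leaves the C–Si bond alone.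

Step 7
Reactants: 12 3,5‑bis(benzyloxy)‑2,4‑bis{[4‑(benzyloxy)‑6‑ethyl‑5‑methyl‑2‑oxo‑2H‑pyran‑3‑yl]methyl}‑6‑(trimethylsilyl)phenol
Product: 13 3,5‑bis(benzyloxy)‑2,4‑bis{[4‑(benzyloxy)‑6‑ethyl‑5‑methyl‑2‑oxo‑2H‑pyran‑3‑yl]methyl}‑6‑(trimethylsilyl)phenyl trifluoromethanesulfonate
Conditions: Tf2O, pyridine, CH2Cl2, −78 → 0 °C
Reagents that add atoms: trifluoromethanesulfonic anhydride, O=S(=O)(OS(=O)(=O)C(F)(F)F)C(F)(F)F
Why: O‑Sulfonylation of the only remaining hydroxyl by the N‑triflylpyridinium ion, the usual last step towards ortho‑silylaryl triflates; the reagent is reactive enough for a doubly ortho‑substituted phenol, and lactones and ethers are not attacked at low temperature.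

Step 8
Reactants: 13 3,5‑bis(benzyloxy)‑2,4‑bis{[4‑(benzyloxy)‑6‑ethyl‑5‑methyl‑2‑oxo‑2H‑pyran‑3‑yl]methyl}‑6‑(trimethylsilyl)phenyl trifluoromethanesulfonate; 14 (2R)‑2‑methylbutanoic acid
Product: 17 (2R)‑1‑[2,4‑bis(benzyloxy)‑3,5‑bis{[4‑(benzyloxy)‑6‑ethyl‑5‑methyl‑2‑oxo‑2H‑pyran‑3‑yl]methyl}‑6‑hydroxyphenyl]‑2‑methylbutan‑1‑one, via caesium (2R)‑2‑methylbutanoate 15 (not isolated), via aryne 16 (not isolated)
Conditions: 14 (3 equiv), Cs2CO3, MeOH, rt, then evaporation and drying; 13, CsF, 18‑crown‑6, THF, 65 °C (sealed tube); 1 M HCl work‑up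
Reagents that add atoms: none
Why: Desilylation of 13 by fluoride with loss of the adjacent triflate releases aryne 16, whose triple bond joins C1 (beside the CH2 arm on C6) and C2 (beside the benzyloxy group on C3). Carboxylate 15 bonds through oxygen to C1, since attack there puts the developing carbanion on C2 next to the electronegative C3 oxygen, while the arm on C6 exerts only a weaker steric bias in the opposite sense. The C2 carbanion then adds to the carbonyl of the freshly formed aryl ester, and the strained four‑membered alkoxide collapses by C–O cleavage to the ortho‑acyl phenoxide, a 1,3 O→C acyl shift of the anionic ortho‑Fries type; one aryl–O and one aryl–C bond are made on adjacent carbons and no ring remains in the product. The closest known reaction is the insertion of arynes from ortho‑silylaryl triflates into the C–O bond of carboxylic acids to give ortho‑hydroxyaryl ketones, applied here to a pentasubstituted aryne. No stereocenter is formed; the (R) centre comes from 14 and is protected by using the pre‑formed salt 15, so that no free acid protonates the carbanion before the shift and no base stronger than fluoride is present, and by working at the lowest temperature at which the aryne forms. Three selectivities are needed: O‑addition at C1 over C2, secured by the C3 benzyloxy group; acyl shift over protonation, secured by the absence of proton donors; and capture by carboxylate over [4+2] addition to a pyranone diene, secured by the excess of 15 and by the fully substituted, hindered dienes.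

Step 9
Reactants: 17 (2R)‑1‑[2,4‑bis(benzyloxy)‑3,5‑bis{[4‑(benzyloxy)‑6‑ethyl‑5‑methyl‑2‑oxo‑2H‑pyran‑3‑yl]methyl}‑6‑hydroxyphenyl]‑2‑methylbutan‑1‑one
Product: 18 (2R)‑1‑{3,5‑bis[(6‑ethyl‑4‑hydroxy‑5‑methyl‑2‑oxo‑2H‑pyran‑3‑yl)methyl]‑2,4,6‑trihydroxyphenyl}‑2‑methylbutan‑1‑one
Conditions: H2 (1 atm), Pd/C, EtOAc–MeOH, rt
Reagents that add atoms: none
Why: Hydrogenolysis of two aryl and two enol benzyl ethers; the tetrasubstituted pyranone double bonds and the hydrogen‑bonded aryl ketone should resist reduction at ambient pressure, and the neutral medium leaves the α‑stereocenter untouched.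

## Compound list

1 | pentan‑3‑one | CCC(=O)CC | starting material
2 | (Z)‑trimethyl(pent‑2‑en‑3‑yloxy)silane | C/C=C(/CC)O[Si](C)(C)C | intermediate
3 | malonyl dichloride | O=C(Cl)CC(=O)Cl | starting material
4 | 6‑ethyl‑4‑hydroxy‑5‑methyl‑2H‑pyran‑2‑one | CCc1oc(=O)cc(O)c1C | intermediate
5 | 3,5‑bis(benzyloxy)phenol | Oc1cc(OCc2ccccc2)cc(OCc2ccccc2)c1 | starting material
6 | 3,5‑bis(benzyloxy)‑2‑bromophenol | Oc1cc(OCc2ccccc2)cc(OCc2ccccc2)c1Br | intermediate
7 | [3,5‑bis(benzyloxy)‑2‑bromophenoxy]trimethylsilane | C[Si](C)(C)Oc1cc(OCc2ccccc2)cc(OCc2ccccc2)c1Br | intermediate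
8 | 3,5‑bis(benzyloxy)‑2‑(trimethylsilyl)phenol | Oc1cc(OCc2ccccc2)cc(OCc2ccccc2)c1[Si](C)(C)C | intermediate
9 | 3‑[(dimethylamino)methyl]‑6‑ethyl‑4‑hydroxy‑5‑methyl‑2H‑pyran‑2‑one | CCc1oc(=O)c(CN(C)C)c(O)c1C | intermediate
10 | 6‑ethyl‑5‑methyl‑3‑methylidene‑2H‑pyran‑2,4(3H)‑dione | CCC1=C(C)C(=O)C(=C)C(=O)O1 | intermediate
11 | 3,5‑bis(benzyloxy)‑2,4‑bis[(6‑ethyl‑4‑hydroxy‑5‑methyl‑2‑oxo‑2H‑pyran‑3‑yl)methyl]‑6‑(trimethylsilyl)phenol | C[Si](C)(C)c1c(O)c(Cc2c(O)c(C)c(CC)oc2=O)c(OCc2ccccc2)c(Cc2c(O)c(C)c(CC)oc2=O)c1OCc3ccccc3 | intermediate
12 | 3,5‑bis(benzyloxy)‑2,4‑bis{[4‑(benzyloxy)‑6‑ethyl‑5‑methyl‑2‑oxo‑2H‑pyran‑3‑yl]methyl}‑6‑(trimethylsilyl)phenol | C[Si](C)(C)c1c(O)c(Cc2c(OCc3ccccc3)c(C)c(CC)oc2=O)c(OCc2ccccc2)c(Cc2c(OCc3ccccc3)c(C)c(CC)oc2=O)c1OCc4ccccc4 | intermediate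
13 | 3,5‑bis(benzyloxy)‑2,4‑bis{[4‑(benzyloxy)‑6‑ethyl‑5‑methyl‑2‑oxo‑2H‑pyran‑3‑yl]methyl}‑6‑(trimethylsilyl)phenyl trifluoromethanesulfonate | C[Si](C)(C)c1c(OS(=O)(=O)C(F)(F)F)c(Cc2c(OCc3ccccc3)c(C)c(CC)oc2=O)c(OCc2ccccc2)c(Cc2c(OCc3ccccc3)c(C)c(CC)oc2=O)c1OCc4ccccc4 | intermediate
14 | (2R)‑2‑methylbutanoic acid | OC(=O)[C@H](C)CC | starting material
15 | caesium (2R)‑2‑methylbutanoate | [Cs+].[O-]C(=O)[C@H](C)CC | intermediate
16 | 3,5‑bis(benzyloxy)‑4,6‑bis{[4‑(benzyloxy)‑6‑ethyl‑5‑methyl‑2‑oxo‑2H‑pyran‑3‑yl]methyl}‑1,2‑didehydrobenzene | C1#CC(Cc2c(OCc3ccccc3)c(C)c(CC)oc2=O)=C(OCc2ccccc2)C(Cc2c(OCc3ccccc3)c(C)c(CC)oc2=O)=C1OCc4ccccc4 | intermediate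
17 | (2R)‑1‑[2,4‑bis(benzyloxy)‑3,5‑bis{[4‑(benzyloxy)‑6‑ethyl‑5‑methyl‑2‑oxo‑2H‑pyran‑3‑yl]methyl}‑6‑hydroxyphenyl]‑2‑methylbutan‑1‑one | O=C([C@H](C)CC)c1c(O)c(Cc2c(OCc3ccccc3)c(C)c(CC)oc2=O)c(OCc2ccccc2)c(Cc2c(OCc3ccccc3)c(C)c(CC)oc2=O)c1OCc4ccccc4 | intermediate
18 | (2R)‑1‑{3,5‑bis[(6‑ethyl‑4‑hydroxy‑5‑methyl‑2‑oxo‑2H‑pyran‑3‑yl)methyl]‑2,4,6‑trihydroxyphenyl}‑2‑methylbutan‑1‑one | CCc1oc(=O)c(Cc2c(O)c(Cc3c(O)c(C)c(CC)oc3=O)c(O)c(C(=O)[C@H](C)CC)c2O)c(O)c1C | target

## Step count and least certain steps

Total step count: 9. Longest linear sequence: 7 steps (5 → 18 through steps 3 to 9; the branch from 1 through steps 1, 2 and 5 to 9 is equally long).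

**Step 8 (key step).** Four things may go wrong:
- The carbanion may be protonated before the acyl shift, so that the reaction stops at the aryl ester.
- The aryne may be taken up by a pyranone diene of a second molecule or by fluoride.
- The carboxylate may add with the opposite orientation, because the arm next to C1 shields that carbon.
- The α‑stereocenter may be partly lost through enolisation of the product ketone in warm, fluoride‑containing medium.

Fallback, setting out from 12 and returning at 17: ipso‑iododesilylation of 12 with N‑iodosuccinimide (the silicon‑bearing carbon is the most electron‑rich of the ring) should give 3,5‑bis(benzyloxy)‑2,4‑bis{[4‑(benzyloxy)‑6‑ethyl‑5‑methyl‑2‑oxo‑2H‑pyran‑3‑yl]methyl}‑6‑iodophenol F1. Carbodiimide esterification of F1 with 14 gives 3,5‑bis(benzyloxy)‑2,4‑bis{[4‑(benzyloxy)‑6‑ethyl‑5‑methyl‑2‑oxo‑2H‑pyran‑3‑yl]methyl}‑6‑iodophenyl (2R)‑2‑methylbutanoate F2. Iodine–lithium exchange on F2 with n‑BuLi at −95 °C, which is faster than addition to the lactones, triggers the anionic ortho‑Fries shift and leads to 17. The same carbanion is reached without an aryne, so orientation and cycloaddition no longer matter.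

**Step 5.** The electrophile 10 may attack the silicon‑bearing carbon with loss of silicon, the C–Si bond may be cleaved by adventitious acid, the second alkylation at the carbon between the two benzyloxy groups may lag, and 4 may couple with 10 to the methylene‑bis(pyranone).

Fallback, setting out from 6 and returning at 11: twofold aminomethylation of 6 with the iminium iodide gives 3,5‑bis(benzyloxy)‑2‑bromo‑4,6‑bis[(dimethylamino)methyl]phenol F3; bromine blocks its carbon and does not leave towards a carbon electrophile. O‑Silylation, bromine–lithium exchange and retro‑Brook shift as in step 4 (tertiary amines tolerate n‑BuLi) give 3,5‑bis(benzyloxy)‑2,4‑bis[(dimethylamino)methyl]‑6‑(trimethylsilyl)phenol F4. Heating F4 with 4 expels dimethylamine to ortho‑ and para‑quinone methides, to which C3 of 4 adds, giving 11. The polarity is reversed, so the silylated ring never meets a carbon electrophile.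

**Step 6.** Etherification may spread to the phenol, or alkylation may go to carbon C3 of the pyranone.

Fallback, setting out from 11 and returning at 12: alkylation with benzyl bromide and KHCO3 in DMF, in which a bicarbonate base ionises only the pyranone enols, so that the site is chosen by acidity of the substrate and not by activation of the alcohol. No new compound arises (F0).

**Step 9.** Hydrogenation may go on to a pyranone double bond or the benzylic carbonyl, or may stall at the hindered ethers.

Fallback, setting out from 17 and returning at 18: Lewis acid debenzylation with BCl3 and pentamethylbenzene as cation scavenger in CH2Cl2 at −78 °C, which involves no hydrogen and no metal surface. No new compound arises (F0).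

## Further compounds

F1 | step 8 | 3,5‑bis(benzyloxy)‑2,4‑bis{[4‑(benzyloxy)‑6‑ethyl‑5‑methyl‑2‑oxo‑2H‑pyran‑3‑yl]methyl}‑6‑iodophenol | Ic1c(O)c(Cc2c(OCc3ccccc3)c(C)c(CC)oc2=O)c(OCc2ccccc2)c(Cc2c(OCc3ccccc3)c(C)c(CC)oc2=O)c1OCc4ccccc4
F2 | step 8 | 3,5‑bis(benzyloxy)‑2,4‑bis{[4‑(benzyloxy)‑6‑ethyl‑5‑methyl‑2‑oxo‑2H‑pyran‑3‑yl]methyl}‑6‑iodophenyl (2R)‑2‑methylbutanoate | Ic1c(OC(=O)[C@H](C)CC)c(Cc2c(OCc3ccccc3)c(C)c(CC)oc2=O)c(OCc2ccccc2)c(Cc2c(OCc3ccccc3)c(C)c(CC)oc2=O)c1OCc4ccccc4
F3 | step 5 | 3,5‑bis(benzyloxy)‑2‑bromo‑4,6‑bis[(dimethylamino)methyl]phenol | CN(C)Cc1c(O)c(Br)c(OCc2ccccc2)c(CN(C)C)c1OCc3ccccc3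
F4 | step 5 | 3,5‑bis(benzyloxy)‑2,4‑bis[(dimethylamino)methyl]‑6‑(trimethylsilyl)phenol | CN(C)Cc1c(O)c([Si](C)(C)C)c(OCc2ccccc2)c(CN(C)C)c1OCc3ccccc3
F0 | step 6 | none | none
F0 | step 9 | none | none
A1 | alternative 1 | (2R)‑1‑[3,5‑bis{[6‑ethyl‑4‑(methoxymethoxy)‑5‑methyl‑2‑oxo‑2H‑pyran‑3‑yl]methyl}‑2,4,6‑tris(methoxymethoxy)phenyl]‑2‑methylbutan‑1‑one | O=C([C@H](C)CC)c1c(OCOC)c(Cc2c(OCOC)c(C)c(CC)oc2=O)c(OCOC)c(Cc2c(OCOC)c(C)c(CC)oc2=O)c1OCOC
A2 | alternative 1 | (2R)‑1‑[3,5‑dibromo‑2,4,6‑tris(methoxymethoxy)phenyl]‑2‑methylbutan‑1‑one | O=C([C@H](C)CC)c1c(OCOC)c(Br)c(OCOC)c(Br)c1OCOC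
A3 | alternative 1 | {[6‑ethyl‑4‑(methoxymethoxy)‑5‑methyl‑2‑oxo‑2H‑pyran‑3‑yl]methyl}zinc bromide | CCc1oc(=O)c(C[Zn]Br)c(OCOC)c1C
A4 | alternative 2 | 3,3'‑{[2,4,6‑tris(benzyloxy)‑1,3‑phenylene]bis(methylene)}bis(6‑ethyl‑4‑hydroxy‑5‑methyl‑2H‑pyran‑2‑one) | CCc1oc(=O)c(Cc2c(OCc3ccccc3)cc(OCc3ccccc3)c(Cc3c(O)c(C)c(CC)oc3=O)c2OCc2ccccc2)c(O)c1C
A5 | alternative 2 | dimethyl (2Z,2'Z)‑3,3'‑{[2,4,6‑tris(benzyloxy)‑1,3‑phenylene]bis[(1‑oxopropane‑3,1‑diyl)oxy]}bis(2‑methylpent‑2‑enoate) | COC(=O)/C(C)=C(/CC)OC(=O)CCc1c(OCc2ccccc2)cc(OCc2ccccc2)c(CCC(=O)O/C(CC)=C(/C)C(=O)OC)c1OCc3ccccc3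
A6 | alternative 3 | (2R)‑1‑[2,4,6‑tris(benzyloxy)‑3,5‑bis[(6‑ethyl‑4‑hydroxy‑5‑methyl‑2‑oxo‑2H‑pyran‑3‑yl)methyl]phenyl]‑2‑methylbutan‑1‑one | O=C([C@H](C)CC)c1c(OCc2ccccc2)c(Cc2c(O)c(C)c(CC)oc2=O)c(OCc2ccccc2)c(Cc2c(O)c(C)c(CC)oc2=O)c1OCc3ccccc3
A7 | alternative 3 | 2,2'‑{[2,4,6‑tris(benzyloxy)‑5‑[(2R)‑2‑methylbutanoyl]‑1,3‑phenylene]bis(methylene)}bis(propanedioyl dichloride) | O=C([C@H](C)CC)c1c(OCc2ccccc2)c(CC(C(=O)Cl)C(=O)Cl)c(OCc2ccccc2)c(CC(C(=O)Cl)C(=O)Cl)c1OCc3ccccc3
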